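All runs come from a simulation on assumed constants.

- A flat target does not mean a still flask: in the ash run the target barely moves after 2.00 h, yet the isomer of the product B, written X, keeps falling.

| flask | substrate | remark | time |
|---|---|---|---|
| ash | 0.65 M | run made earlier |  |
| alder | 0.98 M | run made earlier |  |
| flask | 1.3 M |  | 12 h |

- ash (time / h: isomer of the product B / %, target / %): 0.333: 75.0, 9.3; 0.833: 77.7, 4.8; 2.00: 77.8, 3.7; 5.00: 74.0, 3.8; 12.0: 63.7, 4.1
- alder (time / h: isomer of the product B / %, target / %): 0.333: 73.5, 9.6; 0.833: 78.8, 4.7; 2.00: 78.4, 2.8; 5.00: 72.5, 4.8; 12.0: 65.1, 4.8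

(each reading ± 1 percentage point)



1. time, not beyond 12 h, at which the flask holds most isomer of the product B
2. the amount of isomer of the product B, in percent of the substrate charged, at that time

- Here is the apparent contradiction: from 2.00 h to 12.0 h, the ash run's readings of X fall by 14 percentage points, far more than the 0.4 points by which its target readings rise.
- The mass balance on the charged substrate clears it up. Let U be the unread share, the charge minus X and target. In the ash run U grows by 14 points over those hours, so the X lost there reappears in species that were not read, and the target is no measure of that loss.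
- The useful quantity is therefore the keep factor f, X at 12 h over the highest reading of X, averaged over the two runs: 0.822. The ash run reads 0.819, and the alder run, at 1.51 times the ash charge, reads 0.826.
- The forecast for the flask is 78.5% at 1.2 h, with the caution “The maximum is flat, so its time is poorly fixed.” My own step is to multiply that peak by f, which gives 64.5% of X at 12 h.
- The flask peaks later than forecast, at 1.43 h, with 78.3% of X, and the forecast's height of the peak stands within the margin. Here f gives 64.4% at 12 h, and the flask holds 64.1%, with the isomer of the product A up from 6.49% at 1.43 h to 23.9% at 12.0 h.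

    substrate ⇌ target (K = 2.20, k = 0.00190 s⁻¹)
    target ⇌ isomer of the product A (K = 12.0, k = 1.60 × 10⁻⁴ s⁻¹)
    isomer of the product A ⇌ isomer of the product B (K = 1.50, k = 3.90 × 10⁻⁶ s⁻¹)
    isomer of the product B ⇌ substrate (k = 1.60 × 10⁻⁴ s⁻¹)
    target ⇌ isomer of the product C (K = 0.150, k = 9.10 × 10⁻⁵ s⁻¹)
    substrate ⇌ dormant form (K = 2.60, k = 9.90 × 10⁻⁴ s⁻¹)
    2 substrate → homo dimer (k = 1.40 × 10⁻⁴ M⁻¹ s⁻¹)

- The neighbouring flask, charged with 0.33 M of substrate, a quarter of this flask's charge, peaks at 79.5% of X. Multiplying by f gives 65.3%, and at 12 h that neighbouring flask holds 65.3%.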